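**Plan** (eudesmane numbering: ring A = C1–C5/C10, ring B = C5–C10, C11–C13 = acrylate on C7, C14 = angular methyl, C15 on C4; β = face of C14)

1. Retrosynthesis: the 5-OOH/4(15)-alkene goes back to a 4,5-alkene (ene reaction); the angelate, the acetate and the C12 ester go back to a 3β-ol and a cis 8β,12-lactone (temporary ring); C4–C15 goes back to a diosphenol triflate; ring B is then cut at C6–C7 and C9–C10.
2. Enabling feature: O-bearing C8 lies between C7 and C9 (an acetone unit, both α-carbons donors), while C6 and C10 both hang on C5, which is α to C4 (a masked ketone). C6 and C10 are therefore the allylic-bromide carbon and the β-enone carbon of 2-(bromomethyl)-3-methylcyclohexenone, and both new bonds complete 1,5-dicarbonyl (C4/C8) paths around ring B.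
3. Forward: ring A comes from 3-methylcyclohexenone (→ bromide 4). A valine-derived enamino ester of dimethyl acetylsuccinate (C7, C8, C9, C11, C12) is alkylated at C7 and closes through C9 onto C10 in one flask, giving ring B and the quaternary C10.
4. Then C3=O/C15 are installed (diosphenol, triflate, methylation), the helper ester on C7 is removed, and both ketones are reduced with lactonisation. Methylenation (C13), Mitsunobu angeloylation, lactone opening/acetylation and photo-oxygenation finish the route.
5. Stereochemistry: L-valine sets C7, and C7 relays to C10 through a hydrogen-bonded chair. C7 is later equilibrated to equatorial; C8 and C3 come from hydride attack anti to C14 (C3 then inverted); C5 comes from α-face singlet-oxygen attack.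

Key step: step 5

Assumption: the lithio-enamine of 7 is taken to be alkylated on the face that gives (7R)-8 in toluene–HMPA; the sense of such alkylations inverts with the donor solvent, so the THF regime would be used if the opposite face reacts.

Step 1
Reactants: 1 3-methylcyclohex-2-en-1-one
Product: 2 2-iodo-3-methylcyclohex-2-en-1-one
Conditions: I2, pyridine, CH2Cl2, 0 °C to rt
Reagents that add atoms: iodine, II
Why: Pyridine-mediated addition–elimination (α-iodination of an enone) places iodine on C5, the only vinylic C–H, and no stereocentre is formed.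

Step 2
Reactants: 2 2-iodo-3-methylcyclohex-2-en-1-one
Product: 3 2-(hydroxymethyl)-3-methylcyclohex-2-en-1-one
Conditions: Bu3SnCH2OH, Pd(PPh3)4 (5 mol %), dioxane, 90 °C
Reagents that add atoms: (tributylstannyl)methanol, OC[Sn](CCCC)(CCCC)CCCC
Why: Stille cross-coupling of the α-iodoenone transfers the hydroxymethyl group (C6) to C5 without touching the enone.

Step 3
Reactants: 3 2-(hydroxymethyl)-3-methylcyclohex-2-en-1-one
Product: 4 2-(bromomethyl)-3-methylcyclohex-2-en-1-one
Conditions: CBr4, PPh3, CH2Cl2, 0 °C
Reagents that add atoms: tetrabromomethane, BrC(Br)(Br)Br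
Why: Appel bromination converts the primary allylic alcohol into the bromide under neutral conditions that the enone tolerates.

Step 4
Reactants: 5 dimethyl 2-acetylbutanedioate (dimethyl acetylsuccinate); 6 tert-butyl L-valinate
Product: 7 dimethyl (2Z)-2-[1-({(2S)-1-tert-butoxy-3-methyl-1-oxobutan-2-yl}amino)ethylidene]butanedioate
Conditions: BF3·OEt2 (cat.), toluene, reflux, Dean–Stark
Reagents that add atoms: none
Why: Condensation of the β-keto ester with the primary amine gives the N–H···O=C hydrogen-bonded (Z)-β-enamino ester, the valine stereocentre being untouched.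

Step 5
Reactants: 7 the enamino ester; 4 2-(bromomethyl)-3-methylcyclohex-2-en-1-one
Product: 10 7β-(methoxycarbonyl)-7α-(2-methoxy-2-oxoethyl)-10β-methyl-trans-decalin-4,8-dione (5α-H; 7R,10R), via alkylated imine 8 (not isolated), via bicyclic imine 9 (not isolated)
Conditions: LiN(iPr)2 (1.05 equiv), toluene, HMPA (2 equiv), −78 °C; 4, −78 to −30 °C; then PhCO2H (0.3 equiv), 70 °C; then 1 M aq HCl, THF, 0 °C to rt
Reagents that add atoms: water, O
Why: Proposed new method: the chelated lithio-enamine of 7 is C-alkylated at C7 by the allylic bromide (SN2, the known lithio-enamine alkylation of valine-derived β-enamino esters) to give imine 8; because C7 is now quaternary, acid-catalysed imine–enamine tautomerism can only reach the C9 methyl, and this secondary enamine adds to C10 of the acid-activated enone, after which hydrolysis releases 10 and the auxiliary. The closest known reaction type is the α,α′-annulation of enamines with 2-(bromomethyl)acrylates or 2-(bromomethyl)enones (alkylation, then intramolecular enamine Michael addition); new here is closure on a fully substituted β-carbon. Ring B closes 6-endo-trig (C9 onto C10, the C5=C10 alkene lying inside the new ring), the 5-exo alternative being attack at C5, the electron-rich and fully substituted α-carbon. C7 is set by the valine auxiliary (open face of the chelated aza-enolate) and C10 by relay from C7: in the chair transition state the C7 ester stays hydrogen-bonded to the enamine N–H and is therefore equatorial, which fixes the ring pucker and the enone face, while the alkene geometry forces C14 axial, so the C7 ester and C14 end up cis; C5 arises by protonation and is erased in step 6. The step needs C- over N-alkylation and SN2 over carbonyl addition (soft aza-enolate, primary allylic bromide, −78 °C) and enough driving force for the hindered Michael addition (intramolecular, acid-activated acceptor, irreversible hydrolysis of the product imine).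

Step 6
Reactants: 10 the decalin-4,8-dione
Product: 11 4-hydroxy-7β-(methoxycarbonyl)-7α-(2-methoxy-2-oxoethyl)-10β-methyl-octal-4-ene-3,8-dione (diosphenol)
Conditions: SeO2 (1.2 equiv), dioxane–H2O (20:1), 90 °C
Reagents that add atoms: selenium dioxide, O=[Se]=O
Why: Riley oxidation of the C3 methylene next to the C4 ketone gives the 3,4-dione, which should settle as the 4-hydroxy-4-en-3-one, while the C8 ketone is shielded by quaternary C7 and neopentyl C9.

Step 7
Reactants: 11 the diosphenol
Product: 12 the 4-(trifluoromethanesulfonyloxy)-4-en-3-one (enol triflate of 11)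
Conditions: Tf2O, pyridine, CH2Cl2, −78 to 0 °C
Reagents that add atoms: trifluoromethanesulfonic anhydride, O=S(=O)(OS(=O)(=O)C(F)(F)F)C(F)(F)F
Why: O-Sulfonylation of the acidic diosphenol hydroxyl gives the α-triflyloxy enone, a standard cross-coupling handle.

Step 8
Reactants: 12 the enol triflate
Product: 13 7β-(methoxycarbonyl)-7α-(2-methoxy-2-oxoethyl)-4,10β-dimethyl-octal-4-ene-3,8-dione
Conditions: Me4Sn, Pd(PPh3)4 (5 mol %), LiCl, DMF, 80 °C
Reagents that add atoms: tetramethylstannane, C[Sn](C)(C)C
Why: Stille coupling of the vinyl triflate with tetramethylstannane puts C15 on C4 and completes the 4-methyl-4-en-3-one of ring A.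

Step 9
Reactants: 13 the β-keto diester
Product: 14 methyl 3,8-dioxo-13-noreudesm-4-en-12-oate (7β side chain)
Conditions: LiCl, H2O (2 equiv), DMSO, 150 °C
Reagents that add atoms: none
Why: Krapcho dealkoxycarbonylation removes only the ester β to the C8 ketone, and the enol formed is protonated to the more stable C7 epimer with the acetic ester arm equatorial (7β, cis to C14).

Step 10
Reactants: 14 the enone keto ester
Product: 16 3β-hydroxy-13-noreudesm-4-en-12,8β-olide (cis-fused lactone), via diol ester 15 (not isolated)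
Conditions: NaBH4, CeCl3·7H2O, MeOH, −40 to 0 °C; then PPTS (cat.), toluene, 40 °C
Reagents that add atoms: none
Why: Luche 1,2-reduction delivers hydride to both ketones from the α face (axial attack at C3 gives the equatorial 3β-ol; at C8 the axial C14 blocks the β face, giving the axial 8β-ol), and the 8β-hydroxyl then lactonises onto the cis C7 acetic ester.

Step 11
Reactants: 16 the hydroxy lactone
Product: 19 3β-hydroxyeudesma-4,11(13)-dien-12,8β-olide, via Mannich base 17 (not isolated), via methiodide 18 (not isolated)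
Conditions: LiN(iPr)2 (2.3 equiv), THF, −78 °C; CH2=NMe2+ I−, −78 °C to rt; then MeI, MeOH, rt; then aq NaHCO3, CH2Cl2
Reagents that add atoms: N,N-dimethylmethyleneiminium iodide, C=[N+](C)C.[I-]
Why: Aminomethylation of the lactone enolate (the 3-hydroxyl carried as its alkoxide), quaternisation and E1cB elimination is the standard α-methylenation of γ-lactones, and the transient C11 stereocentre is removed again.

Step 12
Reactants: 19 the hydroxy methylene lactone; 20 angelic acid ((2Z)-2-methylbut-2-enoic acid)
Product: 21 3α-angeloyloxyeudesma-4,11(13)-dien-12,8β-olide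
Conditions: PPh3, DIAD, THF, 0 °C to rt
Reagents that add atoms: none
Why: Mitsunobu esterification displaces the activated equatorial 3β-oxygen by angelate with inversion (SN2), giving the axial 3α-ester without acylating conditions that isomerise the Z acid.

Step 13
Reactants: 21 the angelate lactone
Product: 24 methyl 8β-acetoxy-3α-angeloyloxyeudesma-4,11(13)-dien-12-oate, via lithium carboxylate 22 (not isolated), via hydroxy ester 23 (not isolated)
Conditions: LiOH·H2O (1.2 equiv), THF–H2O, 0 °C; evaporate; MeI, DMF, rt; then Ac2O, DMAP, pyridine, rt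
Reagents that add atoms: lithium hydroxide, [Li+].[OH-]; iodomethane, CI; acetic anhydride, CC(=O)OC(C)=O
Why: Saponification of the conjugated lactone should be much faster than that of the hindered angelate, O-alkylation of the carboxylate gives the methyl ester without acid, and immediate acetylation of the 8β-hydroxyl forestalls relactonisation (C8 keeps its configuration).

Step 14
Reactants: 24 the 4-ene
Product: 25 methyl 8β-acetoxy-3α-angeloyloxy-5α-hydroperoxyeudesma-4(15),11(13)-dien-12-oate (target)
Conditions: O2, tetraphenylporphyrin (cat.), visible light, CH2Cl2, −20 °C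
Reagents that add atoms: oxygen, O=O
Why: Schenck ene reaction of singlet oxygen with the electron-rich tetrasubstituted 4,5-alkene on the α face (axial C14 shields the β face) should abstract a C15 hydrogen, because the other α-face allylic hydrogen (equatorial H-6α) is poorly aligned and H-3 is β, giving the 5α-hydroperoxide and the 4(15)-methylene.

**Compound list**

1 | 3-methylcyclohex-2-en-1-one | CC1=CC(=O)CCC1 | starting material
2 | 2-iodo-3-methylcyclohex-2-en-1-one | CC1=C(I)C(=O)CCC1 | intermediate
3 | 2-(hydroxymethyl)-3-methylcyclohex-2-en-1-one | CC1=C(CO)C(=O)CCC1 | intermediate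
4 | 2-(bromomethyl)-3-methylcyclohex-2-en-1-one | CC1=C(CBr)C(=O)CCC1 | intermediate
5 | dimethyl 2-acetylbutanedioate | COC(=O)CC(C(C)=O)C(=O)OC | starting material
6 | tert-butyl L-valinate | CC(C)[C@H](N)C(=O)OC(C)(C)C | starting material
7 | dimethyl (2Z)-2-[1-({(2S)-1-tert-butoxy-3-methyl-1-oxobutan-2-yl}amino)ethylidene]butanedioate | COC(=O)C\C(C(=O)OC)=C(/C)N[C@@H](C(C)C)C(=O)OC(C)(C)C | intermediate
8 | dimethyl (2R)-2-[1-({(2S)-1-tert-butoxy-3-methyl-1-oxobutan-2-yl}imino)ethyl]-2-[(2-methyl-6-oxocyclohex-1-en-1-yl)methyl]butanedioate | COC(=O)C[C@@](CC1=C(C)CCCC1=O)(C(=O)OC)C(C)=N[C@@H](C(C)C)C(=O)OC(C)(C)C | intermediate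
9 | C8 N-[(2S)-1-tert-butoxy-3-methyl-1-oxobutan-2-yl]imine of 10 | COC(=O)C[C@]1(C(=O)OC)C[C@H]2C(=O)CCC[C@]2(C)CC1=N[C@@H](C(C)C)C(=O)OC(C)(C)C | intermediate
10 | 7β-(methoxycarbonyl)-7α-(2-methoxy-2-oxoethyl)-10β-methyl-trans-decalin-4,8-dione | COC(=O)C[C@]1(C(=O)OC)C[C@H]2C(=O)CCC[C@]2(C)CC1=O | intermediate
11 | 4-hydroxy-4-en-3-one (diosphenol) from 10 | COC(=O)C[C@]1(C(=O)OC)CC2=C(O)C(=O)CC[C@]2(C)CC1=O | intermediate
12 | 4-triflyloxy-4-en-3-one | COC(=O)C[C@]1(C(=O)OC)CC2=C(OS(=O)(=O)C(F)(F)F)C(=O)CC[C@]2(C)CC1=O | intermediate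
13 | 7β-(methoxycarbonyl)-7α-(2-methoxy-2-oxoethyl)-4,10β-dimethyl-octal-4-ene-3,8-dione | COC(=O)C[C@]1(C(=O)OC)CC2=C(C)C(=O)CC[C@]2(C)CC1=O | intermediate
14 | methyl 3,8-dioxo-13-noreudesm-4-en-12-oate | COC(=O)C[C@H]1CC2=C(C)C(=O)CC[C@]2(C)CC1=O | intermediate
15 | methyl 3β,8β-dihydroxy-13-noreudesm-4-en-12-oate | COC(=O)C[C@H]1CC2=C(C)[C@@H](O)CC[C@]2(C)C[C@H]1O | intermediate
16 | 3β-hydroxy-13-noreudesm-4-en-12,8β-olide | O=C(O3)C[C@H]1CC2=C(C)[C@@H](O)CC[C@]2(C)C[C@H]13 | intermediate
17 | 13-(dimethylamino)-3β-hydroxyeudesm-4-en-12,8β-olide (C11 epimers) | CN(C)CC(C(=O)O3)[C@H]1CC2=C(C)[C@@H](O)CC[C@]2(C)C[C@H]13 | intermediate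
18 | N-methyl iodide (trimethylammonium iodide) of 17 | C[N+](C)(C)CC(C(=O)O3)[C@H]1CC2=C(C)[C@@H](O)CC[C@]2(C)C[C@H]13.[I-] | intermediate
19 | 3β-hydroxyeudesma-4,11(13)-dien-12,8β-olide | C=C(C(=O)O3)[C@H]1CC2=C(C)[C@@H](O)CC[C@]2(C)C[C@H]13 | intermediate
20 | angelic acid, (2Z)-2-methylbut-2-enoic acid | C/C=C(/C)C(=O)O | starting material
21 | 3α-angeloyloxyeudesma-4,11(13)-dien-12,8β-olide | C=C(C(=O)O3)[C@H]1CC2=C(C)[C@H](OC(=O)/C(C)=C\C)CC[C@]2(C)C[C@H]13 | intermediate
22 | lithium 3α-angeloyloxy-8β-hydroxyeudesma-4,11(13)-dien-12-oate | [Li+].[O-]C(=O)C(=C)[C@H]1CC2=C(C)[C@H](OC(=O)/C(C)=C\C)CC[C@]2(C)C[C@H]1O | intermediate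
23 | methyl 3α-angeloyloxy-8β-hydroxyeudesma-4,11(13)-dien-12-oate | C=C(C(=O)OC)[C@H]1CC2=C(C)[C@H](OC(=O)/C(C)=C\C)CC[C@]2(C)C[C@H]1O | intermediate
24 | methyl 8β-acetoxy-3α-angeloyloxyeudesma-4,11(13)-dien-12-oate | C=C(C(=O)OC)[C@H]1CC2=C(C)[C@H](OC(=O)/C(C)=C\C)CC[C@]2(C)C[C@H]1OC(C)=O | intermediate
25 | methyl 8β-acetoxy-3α-angeloyloxy-5α-hydroperoxyeudesma-4(15),11(13)-dien-12-oate | C=C(C(=O)OC)[C@H]1C[C@@]2(OO)C(=C)[C@H](OC(=O)/C(C)=C\C)CC[C@]2(C)C[C@H]1OC(C)=O | target

**Step count and risks**

Total: 14 steps. Longest linear sequence: 13 steps (1 → 25 through steps 1–3 and 5–14).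

Step 5 (labelled step). The enamine may fail to add to the fully substituted β-carbon, or may add with poor face selection at C10. The fallback sets out from imine 8, which the lithio-enamine alkylation delivers in any case. Hydrolysis (1 M aq HCl, THF) gives dimethyl (2R)-2-acetyl-2-[(2-methyl-6-oxocyclohex-1-en-1-yl)methyl]butanedioate F1. Ring B is then closed by the base-mediated intramolecular Michael addition of the methyl ketone enolate (KOtBu, t-BuOH–THF, 0 °C), relying on the C7 centre for face bias and on chromatography to remove the C10 epimer. The route is rejoined at 10.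

Step 13. The angelate may be partly saponified, hydroxide may add to the methylene lactone, or the hydroxy ester may relactonise before the acetate is on. The fallback sets out from 19 and moves the opening ahead of the angeloylation:
- Silylation of the 3β-hydroxyl (t-BuMe2SiCl, imidazole, DMF) gives 3β-(tert-butyldimethylsilyloxy)eudesma-4,11(13)-dien-12,8β-olide F2.
- LiOH gives lithium 3β-(tert-butyldimethylsilyloxy)-8β-hydroxyeudesma-4,11(13)-dien-12-oate F3.
- MeI in DMF gives methyl 3β-(tert-butyldimethylsilyloxy)-8β-hydroxyeudesma-4,11(13)-dien-12-oate F4.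
- Ac2O/DMAP gives methyl 8β-acetoxy-3β-(tert-butyldimethylsilyloxy)eudesma-4,11(13)-dien-12-oate F5.
- HF·pyridine in THF gives methyl 8β-acetoxy-3β-hydroxyeudesma-4,11(13)-dien-12-oate F6.
- Mitsunobu inversion of F6 with 20 (PPh3, DIAD) rejoins the route at 24.

Step 6. The SeO2 oxidation may over-oxidise, dehydrogenate the ketone, or attack C9 next to the other ketone. The fallback sets out from 10. The kinetic C3 enolate (LiN(SiMe3)2, THF, −78 °C) is hydroxylated with 2-(phenylsulfonyl)-3-phenyloxaziridine to 3-hydroxy-7β-(methoxycarbonyl)-7α-(2-methoxy-2-oxoethyl)-10β-methyl-trans-decalin-4,8-dione F7. Oxidation of the ketol with Dess–Martin periodinane gives the 3,4-dione, which is the diosphenol 11.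

Further compounds
F1 | step 5 | dimethyl (2R)-2-acetyl-2-[(2-methyl-6-oxocyclohex-1-en-1-yl)methyl]butanedioate | COC(=O)C[C@@](CC1=C(C)CCCC1=O)(C(=O)OC)C(C)=O
F2 | step 13 | 3β-(tert-butyldimethylsilyloxy)eudesma-4,11(13)-dien-12,8β-olide | C=C(C(=O)O3)[C@H]1CC2=C(C)[C@@H](O[Si](C)(C)C(C)(C)C)CC[C@]2(C)C[C@H]13
F3 | step 13 | lithium 3β-(tert-butyldimethylsilyloxy)-8β-hydroxyeudesma-4,11(13)-dien-12-oate | [Li+].[O-]C(=O)C(=C)[C@H]1CC2=C(C)[C@@H](O[Si](C)(C)C(C)(C)C)CC[C@]2(C)C[C@H]1O
F4 | step 13 | methyl 3β-(tert-butyldimethylsilyloxy)-8β-hydroxyeudesma-4,11(13)-dien-12-oate | C=C(C(=O)OC)[C@H]1CC2=C(C)[C@@H](O[Si](C)(C)C(C)(C)C)CC[C@]2(C)C[C@H]1O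
F5 | step 13 | methyl 8β-acetoxy-3β-(tert-butyldimethylsilyloxy)eudesma-4,11(13)-dien-12-oate | C=C(C(=O)OC)[C@H]1CC2=C(C)[C@@H](O[Si](C)(C)C(C)(C)C)CC[C@]2(C)C[C@H]1OC(C)=O
F6 | step 13 | methyl 8β-acetoxy-3β-hydroxyeudesma-4,11(13)-dien-12-oate | C=C(C(=O)OC)[C@H]1CC2=C(C)[C@@H](O)CC[C@]2(C)C[C@H]1OC(C)=O
F7 | step 6 | 3-hydroxy-7β-(methoxycarbonyl)-7α-(2-methoxy-2-oxoethyl)-10β-methyl-trans-decalin-4,8-dione | COC(=O)C[C@]1(C(=O)OC)C[C@H]2C(=O)C(O)CC[C@]2(C)CC1=O
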